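**Retrosynthetic overview**

1. Ring B is the acyl ring (C1' carbonyl carbon, C2' OMe, C3' Me, C4' OH, C5' Cl, C6' Me) and ring A the phenol ring (C1 CO2Me, C2 OH, C3/C5/C6 Me, C4 O-acyl). The route rests on the adjacent C6' methyl and C5' chlorine of ring B, which lie between C1' and the oxygen-bearing C4', so a C5'–C6' aryne flanked by a C1' oxazoline and a C4' acetal oxygen can take up both in one operation.
2. Last disconnection: the depside ester C1'(=O)–O4, giving the O4'-methoxymethyl ring B acid and methyl 2,4-dihydroxy-3,5,6-trimethylbenzoate (from methyl atratate by C5 formylation and reduction).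
3. The ring B acid comes from a 4,4-dimethyloxazoline by N-methylation, hydride reduction, hydrolysis to the aldehyde and chlorite oxidation.
4. Key disconnection: C6'–CH3 and C5'–Cl, back to the 5'-chloro-6'-H aryl oxazoline (C6' lithiation, loss of LiCl, CH3Li addition, C2Cl6 quench), which is made from methyl 2,4-dihydroxy-3-methylbenzoate.
5. Ring order: both benzene rings are bought; the only ring made is the auxiliary oxazoline (step 6), which is opened again in step 9.

Key step: step 7

Remark: the target has no stereocentre, so only regiochemistry has to be controlled; both hydroxybenzoate starting materials are taken as purchasable.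

**Step 1**
Reactants: 1 methyl 2,4-dihydroxy-3-methylbenzoate
Product: 2 methyl 5-chloro-2,4-dihydroxy-3-methylbenzoate
Conditions: SO2Cl2 (1.05 equiv), CH2Cl2–Et2O, 0 °C to rt
Reagents that add atoms: sulfuryl chloride, O=S(=O)(Cl)Cl
Why: Electrophilic aromatic chlorination should go to C5, which is ortho to the 4-hydroxyl and para to the 2-hydroxyl, whereas C6 is meta to both and next to the ester.

**Step 2**
Reactants: 2 methyl 5-chloro-2,4-dihydroxy-3-methylbenzoate
Product: 3 methyl 5-chloro-2-hydroxy-4-(methoxymethoxy)-3-methylbenzoate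
Conditions: MOMCl, i-Pr2NEt, CH2Cl2, 0 °C to rt
Reagents that add atoms: chloromethyl methyl ether, COCCl
Why: O-alkylation with an α-chloro ether (Williamson type) should take the free, more acidic 4-hydroxyl, because the 2-hydroxyl is held in a hydrogen bond to the ester carbonyl.

**Step 3**
Reactants: 3 methyl 5-chloro-2-hydroxy-4-(methoxymethoxy)-3-methylbenzoate
Product: 4 methyl 5-chloro-2-methoxy-4-(methoxymethoxy)-3-methylbenzoate
Conditions: MeI, K2CO3, DMF, 50 °C
Reagents that add atoms: iodomethane, CI
Why: Williamson etherification in a dipolar solvent breaks the salicylate hydrogen bond and methylates the only remaining hydroxyl, while acetal, ester and aryl chloride are inert.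

**Step 4**
Reactants: 4 methyl 5-chloro-2-methoxy-4-(methoxymethoxy)-3-methylbenzoate
Product: 5 5-chloro-2-methoxy-4-(methoxymethoxy)-3-methylbenzoic acid
Conditions: LiOH, THF–MeOH–H2O, 50 °C; then cold 1 M HCl to pH 3
Reagents that add atoms: lithium hydroxide, [Li+].[OH-]
Why: Saponification of a benzoate with a single ortho substituent is unhindered, the acetal is stable to base, and a brief cold acidification frees the acid without cleaving the methoxymethyl ether.

**Step 5**
Reactants: 5 5-chloro-2-methoxy-4-(methoxymethoxy)-3-methylbenzoic acid; 6 2-amino-2-methylpropan-1-ol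
Product: 8 5-chloro-N-(1-hydroxy-2-methylpropan-2-yl)-2-methoxy-4-(methoxymethoxy)-3-methylbenzamide, via acid chloride 7 (not isolated)
Conditions: 1-chloro-N,N,2-trimethylprop-1-en-1-amine (1.05 equiv), CH2Cl2, 0 °C to rt; then 6, Et3N, 0 °C to rt
Reagents that add atoms: none
Why: The chloroenamine makes the acid chloride without releasing HCl, so the acetal survives, and Schotten–Baumann-type acylation of the amino alcohol then occurs at nitrogen in preference to oxygen.

**Step 6**
Reactants: 8 5-chloro-N-(1-hydroxy-2-methylpropan-2-yl)-2-methoxy-4-(methoxymethoxy)-3-methylbenzamide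
Product: 10 2-[5-chloro-2-methoxy-4-(methoxymethoxy)-3-methylphenyl]-4,4-dimethyl-4,5-dihydrooxazole, via mesylate 9 (not isolated)
Conditions: MsCl, Et3N (3 equiv), CH2Cl2, 0 °C to reflux
Reagents that add atoms: none
Why: Cyclodehydration of a β-hydroxy amide: the primary alcohol is mesylated and the amide oxygen displaces the mesylate in a 5-exo-tet closure helped by the gem-dimethyl group, under basic conditions that spare the acetal (SOCl2 would release HCl and is avoided).

**Step 7**
Reactants: 10 2-[5-chloro-2-methoxy-4-(methoxymethoxy)-3-methylphenyl]-4,4-dimethyl-4,5-dihydrooxazole; 11 methyllithium; 12 hexachloroethane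
Product: 16 2-[3-chloro-6-methoxy-4-(methoxymethoxy)-2,5-dimethylphenyl]-4,4-dimethyl-4,5-dihydrooxazole, via C6'-aryllithium 13 (not isolated), via C5'-C6' aryne 14 (not isolated), via C5'-aryllithium 15 (not isolated)
Conditions: sec-BuLi (1.0 equiv), THF, −78 °C; CH3Li (4 equiv), −78 to −10 °C; C2Cl6 (6 equiv), −78 °C to rt
Reagents that add atoms: methyllithium, [Li]C; hexachloroethane, ClC(Cl)(Cl)C(Cl)(Cl)Cl
Why: sec-BuLi removes the only ring hydrogen, C6'-H, which is flanked by chlorine and the oxazoline (directed ortho-metalation, fast at −78 °C where displacement of the C2' methoxy group is still slow), and the chelated aryllithium 13 loses LiCl on warming to give the C5'–C6' aryne 14. CH3Li bound to the oxazoline nitrogen adds at C6' (new C6'–CH3 bond) and the charge arrives at C5', beside the inductively withdrawing, lithium-binding C4' acetal oxygen, so both flanking groups call for the same orientation. C2Cl6 then transfers electrophilic chlorine to aryllithium 15 (new C5'–Cl bond), putting chlorine back on the carbon that lost it, so the net change is C6'-H to C6'-CH3 on a ring that ends up hexasubstituted. This is the known tandem organolithium addition and electrophile trapping of arynes generated from 3-chloroaryl oxazolines; no ring is closed and no stereocentre is formed. The step needs methyl at C6' and not C5', and aryne chemistry in place of SNAr loss of the C2' methoxy group: the first rests on oxazoline delivery reinforced by the 3-alkoxyaryne polarisation, the second on the ring being an aryl anion (13 or 15) whenever free alkyllithium is present above −78 °C, and sec-BuLi is used for the metalation because CH3Li is a slow kinetic base.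

**Step 8**
Reactants: 16 2-[3-chloro-6-methoxy-4-(methoxymethoxy)-2,5-dimethylphenyl]-4,4-dimethyl-4,5-dihydrooxazole
Product: 17 2-[3-chloro-6-methoxy-4-(methoxymethoxy)-2,5-dimethylphenyl]-3,4,4-trimethyl-4,5-dihydrooxazol-3-ium iodide
Conditions: MeI (excess), MeNO2, 70 °C, sealed vessel
Reagents that add atoms: iodomethane, CI
Why: Menshutkin N-alkylation at the only nucleophilic site, the sp2 nitrogen, which lies away from the twisted aryl ring, while the neopentyl-type C5 of the 4,4-dimethyl ring resists opening by iodide.

**Step 9**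
Reactants: 17 2-[3-chloro-6-methoxy-4-(methoxymethoxy)-2,5-dimethylphenyl]-3,4,4-trimethyl-4,5-dihydrooxazol-3-ium iodide
Product: 19 3-chloro-6-methoxy-4-(methoxymethoxy)-2,5-dimethylbenzaldehyde, via N-methyl oxazolidine 18 (not isolated)
Conditions: NaBH4, MeOH–THF, 0 °C; then aqueous oxalic acid, THF, rt
Reagents that add atoms: water, O
Why: Hydride reduction of the iminium-type C2 gives the N,O-aminal, which mild aqueous acid should hydrolyse to the aldehyde at room temperature while the aryl methoxymethyl ether persists; this is the standard reductive unmasking of crowded aryl oxazolines, for which direct hydrolysis is too slow.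

**Step 10**
Reactants: 19 3-chloro-6-methoxy-4-(methoxymethoxy)-2,5-dimethylbenzaldehyde
Product: 20 3-chloro-6-methoxy-4-(methoxymethoxy)-2,5-dimethylbenzoic acid
Conditions: NaClO2, NaH2PO4, 2-methylbut-2-ene, t-BuOH–H2O, rt
Reagents that add atoms: sodium chlorite, [Na+].[O-]Cl=O
Why: Pinnick oxidation converts hindered aryl aldehydes to acids at buffered pH 3–4, which the acetal tolerates, and the fully substituted ring offers no site for chlorination by the scavenged HOCl.

**Step 11**
Reactants: 21 methyl atratate (methyl 2,4-dihydroxy-3,6-dimethylbenzoate)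
Product: 22 methyl 3-formyl-4,6-dihydroxy-2,5-dimethylbenzoate (formyl at C5 of the atratate numbering)
Conditions: Cl2CHOMe, TiCl4, CH2Cl2, −10 °C to rt; then aqueous HCl
Reagents that add atoms: dichloromethyl methyl ether, COC(Cl)Cl; water, O
Why: Rieche formylation places the formyl group on the only unsubstituted ring carbon, ortho to the 4-hydroxyl and para to the 2-hydroxyl, with the titanium phenoxide guiding the electrophile.

**Step 12**
Reactants: 22 methyl 3-formyl-4,6-dihydroxy-2,5-dimethylbenzoate
Product: 23 methyl 2,4-dihydroxy-3,5,6-trimethylbenzoate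
Conditions: Et3SiH (3 equiv), TFA, CH2Cl2, rt
Reagents that add atoms: none
Why: Ionic hydrogenation: protonation gives a benzylic cation stabilised by the ortho and para hydroxyls, the silane delivers hydride twice (through the benzylic alcohol) and the formyl group ends as methyl while the ester is untouched.

**Step 13**
Reactants: 20 3-chloro-6-methoxy-4-(methoxymethoxy)-2,5-dimethylbenzoic acid; 23 methyl 2,4-dihydroxy-3,5,6-trimethylbenzoate
Product: 25 methyl 4-{[3-chloro-6-methoxy-4-(methoxymethoxy)-2,5-dimethylbenzoyl]oxy}-2-hydroxy-3,5,6-trimethylbenzoate, via acid chloride 24 (not isolated)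
Conditions: 1-chloro-N,N,2-trimethylprop-1-en-1-amine, CH2Cl2, 0 °C to rt; then 23, Cs2CO3 (1.1 equiv), MeCN, rt to 50 °C
Reagents that add atoms: none
Why: Depside esterification by phenoxide acylation with an acid chloride made under neutral conditions: the 4-hydroxyl, para to the ester and not hydrogen-bonded, is the more acidic and is the one ionised by Cs2CO3, whereas the 2-hydroxyl stays chelated to the ester carbonyl.

**Step 14**
Reactants: 25 methyl 4-{[3-chloro-6-methoxy-4-(methoxymethoxy)-2,5-dimethylbenzoyl]oxy}-2-hydroxy-3,5,6-trimethylbenzoate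
Product: 26 methyl 4-[(3-chloro-4-hydroxy-6-methoxy-2,5-dimethylbenzoyl)oxy]-2-hydroxy-3,5,6-trimethylbenzoate (CNP0121273.0)
Conditions: TFA–CH2Cl2–H2O, 0 °C to rt
Reagents that add atoms: none
Why: Acid-catalysed acetal hydrolysis removes the methoxymethyl ether, while the doubly ortho-shielded aryl ester and the chelated methyl ester should not hydrolyse under these conditions.

**Compound list**

1 | methyl 2,4-dihydroxy-3-methylbenzoate | COC(=O)c1ccc(O)c(C)c1O | starting material
2 | methyl 5-chloro-2,4-dihydroxy-3-methylbenzoate | COC(=O)c1cc(Cl)c(O)c(C)c1O | intermediate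
3 | methyl 5-chloro-2-hydroxy-4-(methoxymethoxy)-3-methylbenzoate | COCOc1c(Cl)cc(C(=O)OC)c(O)c1C | intermediate
4 | methyl 5-chloro-2-methoxy-4-(methoxymethoxy)-3-methylbenzoate | COCOc1c(Cl)cc(C(=O)OC)c(OC)c1C | intermediate
5 | 5-chloro-2-methoxy-4-(methoxymethoxy)-3-methylbenzoic acid | COCOc1c(Cl)cc(C(=O)O)c(OC)c1C | intermediate
6 | 2-amino-2-methylpropan-1-ol | CC(C)(N)CO | starting material
7 | 5-chloro-2-methoxy-4-(methoxymethoxy)-3-methylbenzoyl chloride (not isolated) | COCOc1c(Cl)cc(C(Cl)=O)c(OC)c1C | intermediate
8 | 5-chloro-N-(1-hydroxy-2-methylpropan-2-yl)-2-methoxy-4-(methoxymethoxy)-3-methylbenzamide | COCOc1c(Cl)cc(C(=O)NC(C)(C)CO)c(OC)c1C | intermediate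
9 | 2-[5-chloro-2-methoxy-4-(methoxymethoxy)-3-methylbenzamido]-2-methylpropyl methanesulfonate (not isolated) | COCOc1c(Cl)cc(C(=O)NC(C)(C)COS(C)(=O)=O)c(OC)c1C | intermediate
10 | 2-[5-chloro-2-methoxy-4-(methoxymethoxy)-3-methylphenyl]-4,4-dimethyl-4,5-dihydrooxazole | COCOc1c(Cl)cc(C2=NC(C)(C)CO2)c(OC)c1C | intermediate
11 | methyllithium | [Li]C | starting material
12 | hexachloroethane | ClC(Cl)(Cl)C(Cl)(Cl)Cl | starting material
13 | 2-[5-chloro-6-lithio-2-methoxy-4-(methoxymethoxy)-3-methylphenyl]-4,4-dimethyl-4,5-dihydrooxazole (C6'-aryllithium, not isolated) | COCOc1c(Cl)c([Li])c(C2=NC(C)(C)CO2)c(OC)c1C | intermediate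
14 | 2-[5,6-didehydro-2-methoxy-4-(methoxymethoxy)-3-methylphenyl]-4,4-dimethyl-4,5-dihydrooxazole (C5'–C6' aryne, not isolated) | COCOC1=C(C)C(OC)=C(C2=NC(C)(C)CO2)C#C1 | intermediate
15 | 2-[3-lithio-6-methoxy-4-(methoxymethoxy)-2,5-dimethylphenyl]-4,4-dimethyl-4,5-dihydrooxazole (C5'-aryllithium, not isolated) | COCOc1c([Li])c(C)c(C2=NC(C)(C)CO2)c(OC)c1C | intermediate
16 | 2-[3-chloro-6-methoxy-4-(methoxymethoxy)-2,5-dimethylphenyl]-4,4-dimethyl-4,5-dihydrooxazole | COCOc1c(Cl)c(C)c(C2=NC(C)(C)CO2)c(OC)c1C | intermediate
17 | 2-[3-chloro-6-methoxy-4-(methoxymethoxy)-2,5-dimethylphenyl]-3,4,4-trimethyl-4,5-dihydrooxazol-3-ium iodide | COCOc1c(Cl)c(C)c(C2=[N+](C)C(C)(C)CO2)c(OC)c1C.[I-] | intermediate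
18 | 2-[3-chloro-6-methoxy-4-(methoxymethoxy)-2,5-dimethylphenyl]-3,4,4-trimethyloxazolidine (racemic at C2, not isolated) | COCOc1c(Cl)c(C)c(C2OCC(C)(C)N2C)c(OC)c1C | intermediate
19 | 3-chloro-6-methoxy-4-(methoxymethoxy)-2,5-dimethylbenzaldehyde | COCOc1c(Cl)c(C)c(C=O)c(OC)c1C | intermediate
20 | 3-chloro-6-methoxy-4-(methoxymethoxy)-2,5-dimethylbenzoic acid | COCOc1c(Cl)c(C)c(C(=O)O)c(OC)c1C | intermediate
21 | methyl atratate (methyl 2,4-dihydroxy-3,6-dimethylbenzoate) | COC(=O)c1c(C)cc(O)c(C)c1O | starting material
22 | methyl 3-formyl-4,6-dihydroxy-2,5-dimethylbenzoate | COC(=O)c1c(C)c(C=O)c(O)c(C)c1O | intermediate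
23 | methyl 2,4-dihydroxy-3,5,6-trimethylbenzoate | COC(=O)c1c(C)c(C)c(O)c(C)c1O | intermediate
24 | 3-chloro-6-methoxy-4-(methoxymethoxy)-2,5-dimethylbenzoyl chloride (not isolated) | COCOc1c(Cl)c(C)c(C(Cl)=O)c(OC)c1C | intermediate
25 | methyl 4-{[3-chloro-6-methoxy-4-(methoxymethoxy)-2,5-dimethylbenzoyl]oxy}-2-hydroxy-3,5,6-trimethylbenzoate | COC(=O)c1c(C)c(C)c(OC(=O)c2c(C)c(Cl)c(OCOC)c(C)c2OC)c(C)c1O | intermediate
26 | methyl 4-[(3-chloro-4-hydroxy-6-methoxy-2,5-dimethylbenzoyl)oxy]-2-hydroxy-3,5,6-trimethylbenzoate | COC(=O)c1c(C)c(C)c(OC(=O)c2c(C)c(Cl)c(O)c(C)c2OC)c(C)c1O | target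

**Step count and risks**

Total steps: 14. Longest linear sequence: 12 steps (steps 1–10, 13 and 14, from compound 1).

Steps most likely to fail:

1. Step 7. Alkyllithium may displace the C2' methoxy group (SNAr on the o-methoxyaryl oxazoline) before metalation is complete, residual sec-BuLi may add to the aryne in place of CH3Li, methyl may add at C5' to some extent, or aryllithium 15 may be protonated before it is chlorinated. Fallback: give up the aryne and buy the C6' methyl with the ring. The fallback sets out from methyl atratate 21. SO2Cl2 in CH2Cl2 should chlorinate its only free ring position to give methyl 3-chloro-4,6-dihydroxy-2,5-dimethylbenzoate F1. MOMCl and i-Pr2NEt should then protect the non-chelated hydroxyl to give methyl 3-chloro-6-hydroxy-4-(methoxymethoxy)-2,5-dimethylbenzoate F2. MeI and K2CO3 in DMF should give methyl 3-chloro-6-methoxy-4-(methoxymethoxy)-2,5-dimethylbenzoate F3. KOH in DMSO–H2O at 90 °C should hydrolyse the hindered ester, and the fallback comes back to the route at acid 20.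

2. Step 13. Both partners carry two ortho substituents, so addition to the shielded carbonyl of 24 may be slow enough for hydrolysis of the acid chloride or acylation at O2 to compete. Fallback: change the mechanism to capture of a linear acylium ion under acidic conditions, with an acid-stable acetate on O4'. The fallback sets out from acid 20. 2 M HCl in THF at 50 °C should remove the acetal to give 3-chloro-4-hydroxy-6-methoxy-2,5-dimethylbenzoic acid F4. Ac2O in pyridine followed by water should give 4-acetoxy-3-chloro-6-methoxy-2,5-dimethylbenzoic acid F5. Trifluoroacetic anhydride in toluene at rt should join F5 to the 4-hydroxyl of phenol 23 to give methyl 4-[(4-acetoxy-3-chloro-6-methoxy-2,5-dimethylbenzoyl)oxy]-2-hydroxy-3,5,6-trimethylbenzoate F6. Aqueous NH3 in THF at 0 °C should cleave the unhindered acetate and spare the crowded depside ester, and the fallback comes back to the route at target 26.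

3. Step 9. Hydrolysis of the crowded N,O-aminal may stall under acid mild enough to keep the methoxymethyl ether, or the ether may be lost in part when the acid is strengthened, giving a mixture. Fallback: accept full deprotection and re-protect. The fallback sets out from oxazolinium salt 17. NaBH4 reduction to 18 followed by 2 M HCl in THF at 50 °C should hydrolyse both the aminal and the acetal to give 3-chloro-4-hydroxy-6-methoxy-2,5-dimethylbenzaldehyde F7. MOMCl and i-Pr2NEt in CH2Cl2 should re-install the ether, and the fallback comes back to the route at aldehyde 19.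

**Further compounds**

F1 | step 7 | methyl 3-chloro-4,6-dihydroxy-2,5-dimethylbenzoate | COC(=O)c1c(C)c(Cl)c(O)c(C)c1O
F2 | step 7 | methyl 3-chloro-6-hydroxy-4-(methoxymethoxy)-2,5-dimethylbenzoate | COCOc1c(Cl)c(C)c(C(=O)OC)c(O)c1C
F3 | step 7 | methyl 3-chloro-6-methoxy-4-(methoxymethoxy)-2,5-dimethylbenzoate | COCOc1c(Cl)c(C)c(C(=O)OC)c(OC)c1C
F4 | step 13 | 3-chloro-4-hydroxy-6-methoxy-2,5-dimethylbenzoic acid | COc1c(C)c(O)c(Cl)c(C)c1C(=O)O
F5 | step 13 | 4-acetoxy-3-chloro-6-methoxy-2,5-dimethylbenzoic acid | COc1c(C)c(OC(C)=O)c(Cl)c(C)c1C(=O)O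
F6 | step 13 | methyl 4-[(4-acetoxy-3-chloro-6-methoxy-2,5-dimethylbenzoyl)oxy]-2-hydroxy-3,5,6-trimethylbenzoate | COC(=O)c1c(C)c(C)c(OC(=O)c2c(C)c(Cl)c(OC(C)=O)c(C)c2OC)c(C)c1O
F7 | step 9 | 3-chloro-4-hydroxy-6-methoxy-2,5-dimethylbenzaldehyde | COc1c(C)c(O)c(Cl)c(C)c1C=O
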